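**Two runs.** The noon run, with reagent at 62.0% of the solid charge, shows 12.5% target at 90.0 min, and the dusk run, at 29.0%, shows 6.7%. That reading ratio of 1.87 stands beside a reagent ratio of 2.14, so I scale target with reagent and keep the last slope of the noon run.

| setting | dusk | noon | larch | elm |
|---|---|---|---|---|
| solid substrate | 0.10 M | 0.10 M | 0.10 M | 0.10 M |
| reagent | 0.029 M | 0.062 M | 0.0500 M | 0.0900 M |
| remark | run made earlier | run made earlier |  |  |
| time |  |  | 10 h | 3.0 h |

| run | time / min | target / % | solid substrate / % |
|---|---|---|---|
| dusk | 15.0 | 0 | 91.8 |
| dusk | 30.0 | 0.8 | 85.2 |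
| dusk | 50.0 | 2.9 | 75.7 |
| dusk | 60.0 | 3.1 | 69.7 |
| dusk | 80.0 | 5.2 | 62.4 |
| dusk | 90.0 | 6.7 | 57.3 |
| noon | 8.00 | 0.8 | 95.5 |
| noon | 12.0 | 0.5 | 93.2 |
| noon | 20.0 | 1.6 | 88.4 |
| noon | 30.0 | 1.6 | 83.5 |
| noon | 50.0 | 5.7 | 75.6 |
| noon | 90.0 | 12.5 | 56.0 |

(readings scatter by 0.5 percentage points)

- the winner by amount of target, in percent of the solid substrate charged; "neither" if no more than 2 percentage points parts them (larch / elm / neither)
- how much target is there at the end, in percent of the solid substrate charged: larch
- how much target is there at the end, in percent of the solid substrate charged: elm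

- given per volume of solution although it is solid: solid substrate
- the numbers in the tables scatter with a standard deviation of 0.5 percentage points
- at the start none of the solid substrate is in solution
- what has only dissolved of solid substrate counts as not reacted

**Opening the ledger.** Larch charges less reagent than solid substrate, so reagent is its limiting reagent. I carry the reagent ceiling, the charged reagent as a share of the charged solid substrate 50.0%, and I assume that each target costs one reagent. The debits are target, unused reagent, and any other use of reagent, which the readings don't show.

**Booking both.** In larch the scaled line meets the ceiling at 6.35 h, earlier than its 10 h, so I book larch at 50.0% less the unseen debit. In elm the line reaches 40.4% at 3.0 h, lower than its ceiling of 90.0%, so I book elm on the line.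

**The result.** The forecast names larch, with 47% for larch, because “reaction runs nearly to exhaustion of reagent”, and 36% for elm, where I have 40.4%. The flask gives 41.1% in larch and 35.6% in elm, so larch has more.

    starting material ⇌ intermediate A (K = 2.18, k = 8.06 × 10⁻⁴ s⁻¹)
    starting material + reagent → target (k = 0.00538 M⁻¹ s⁻¹)
    starting material + reagent ⇌ intermediate B (K = 8.10 M⁻¹, k = 0.00148 M⁻¹ s⁻¹)
    reagent + intermediate B → intermediate C (k = 0.00509 M⁻¹ s⁻¹)
    intermediate C → side product (k = 2.68 × 10⁻⁵ s⁻¹)
    solid substrate ⇌ starting material, rate k6*(cs6 - [starting material]) while solid is left; crystals form when [starting material] > cs6 (solubility = 0.0630 M, k = 1.47 × 10⁻⁴ s⁻¹)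

**Books closed.** Target in larch takes 82.2% of the ceiling. Unused reagent in larch stands at 3.5% of its own charge at 10.0 h. Of the solid charge in larch, intermediate B holds 0.386% at one reagent, while intermediate C and side product hold 1.72% and 1.67%, at two reagent each. The larch entries sum to 50.0% of the solid charge, against the ceiling of 50.0%. A neighbour of larch, charged with 0.40 M of solid substrate, has a ceiling of 12.5%. It ends at 10.7% target, 85.6% of that ceiling, with 0.80% of its reagent unused.

The earlier runs and the new flask are simulated from invented constants; the scatter is artificial.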